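All runs were generated by integration for an exercise; the scatter is artificial.

The product was what I followed first: in the runs below, its late slope fell as capture agent went up.

| flask | substrate | coupling partner | capture agent | free catalyst | second catalyst | remark | time |
|---|---|---|---|---|---|---|---|
| oak | 0.40 M | 1 M | 0.32 M | 4 mM | 4 mM | run made earlier |  |
| elm | 0.40 M | 1 M | 1.4 M | 4 mM | 4 mM | run made earlier |  |
| east | 0.40 M | 1.00 M | 0.400 M | 4.0 mM | 4.0 mM |  | 30 h |
| south-east | 0.40 M | 1.00 M | 0.800 M | 4.0 mM | 4.0 mM |  | 30 h |
| south | 0.40 M | 1.00 M | 1.60 M | 4.0 mM | 4.0 mM |  | 30 h |

- oak (time / h: product / %): 2.50: 1.9; 8.00: 7.4; 15.0: 19.4; 20.0: 25.5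
- elm (time / h: product / %): 1.50: 1.3; 4.00: 2.0; 10.0: 8.0; 20.0: 16.9

(standard deviation of a reading: 0.5 percentage points)

* which of the two there is more of at the end, east (product / trapped intermediate)
* which of the two there is more of at the end, south-east (product / trapped intermediate)
* which of the two there is more of at the end, south (product / trapped intermediate)
* product at the end, in percent of the substrate charged, east
* product at the end, in percent of the substrate charged, south-east
* product at the end, in percent of the substrate charged, south

Did capture agent really take material from product? Between its second and last readings the oak run rose by 0.0151 h⁻¹ of the charge, and the elm run from its third reading rose by 0.00890 h⁻¹, so oak ran faster by a factor of 1.69. I assumed that one intermediate was fed equally in both runs, since their substrate and free catalyst charges matched, and that it split two ways. Trapped intermediate formed per product formed is then b·c(capture agent), a selectivity factor in which the capture coefficient b is that ratio per mole per litre of capture agent. The slope ratio gave b = 0.810 M⁻¹, as a reading with the scatter of the tables.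

Which species led at the end? My reckoned split was 0.324 in east, 0.648 in south-east and 1.30 in south. I therefore expected product to lead in east and south-east, and trapped intermediate to lead in south.

How much product? The oak slope, multiplied by 1.26 to restore what was captured, gave a substrate loss of 0.0190 h⁻¹, taken as first order. That meant 43.4 % consumed by 30 h, with the material between counted as nothing. My product figures were 32.8 %, 26.4 % and 18.9 %.

The forecast differed: it gave 35.5 %, 30 % and 23 %, used 0.6 per molar as its coefficient, and chose product for south, adding “South is nearly a tie with trapped”.

The flask gave 35.3 %, 28.4 % and 20.3 % of product, and south held 30.5 % of trapped intermediate, so trapped intermediate led there, against the forecast.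

    substrate + free catalyst → free catalyst + open intermediate (k = 6.38 M⁻¹ h⁻¹)
    second catalyst + open intermediate ⇌ catalyst intermediate (K = 1.13 M⁻¹, k = 78.0 M⁻¹ h⁻¹)
    coupling partner + catalyst intermediate → second catalyst + product (k = 122 M⁻¹ h⁻¹)
    open intermediate + capture agent → trapped intermediate (k = 0.190 M⁻¹ h⁻¹)

The ratio to watch, trapped intermediate over product, stood at 1.50 at the end in south, where I had carried 1.30. At the charged amounts in south, open intermediate went on to product with a pseudo-first-order rate constant of 0.199 h⁻¹ and met capture agent with 0.304 h⁻¹, which is more than the first. A neighbour of south with 0.016 M of free catalyst reached 37.9 % of product and 56.1 % of trapped intermediate, a ratio of 1.48.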